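Atoms are numbered in the heavy-atom order of the target SMILES (C1 to O34). Ring A = C5–C9, ring B = C2–C6/C12/C15, ring C = C18/C19/C29–C32, ring D = oxepane C19/C21–C23/C25/O28/C29.
Cuts: C32–C33, then C17–C18, which separates an A/B allylic bromide from a C/D enone. In the A/B half the cuts are O11–C9 with H–C5, C12–C15, C15=C16 and C3–C4. In the C/D half they are C18–C19 and C25–O28.
Enabling feature: C6 of ring A bears quaternary C12 with two methyl groups at the position where the stereocentre of (R)-limonene holds an isopropenyl group. Ring A with C4, C10 and a C5=C9 bond is what cleavage of the limonene ring alkene and aldol re-closure deliver. One hydrogen atom added to C14 therefore creates the C12 radical that closes ring B on C15.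
Forward order: ring A (aldol), chain C3–C2–C15–C17, ring B (radical closure), syn hydration of C5=C9, C15=C16. Rings D and C form together in one epoxide cascade. The halves are joined at C17–C18 and C33 is added last.
Stereochemistry: C6 comes from limonene and C2 from (S)-3-bromo-2-methylpropan-1-ol. C5 and C9 come from syn hydroboration anti to C12. C23, C19 and C29 come from Shi epoxidation. C18 is set by equilibration, C32 by equatorial methyl addition, and the E alkene by allylic strain against C12.

Key step: step 9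

Remark: the ring-closure product of step 9 is drawn as the expected C15 epimer and the alkylation product of step 20 as the expected kinetic C18 epimer. C15 is erased in step 12 and C18 is equilibrated in step 21. The D-fructose-derived ketone is assumed to give its usual R,R-epoxides with trisubstituted E-alkenes.

Step 1
Reactants: 1 (R)-(+)-limonene
Product: 3 (3R)-6-oxo-3-(prop-1-en-2-yl)heptanal, via limonene ring ozonide 2 (not isolated)
Conditions: O3 (1 equiv), CH2Cl2, −78 °C; then Me2S, −78 °C to rt
Reagents that add atoms: ozone, [O-][O+]=O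
Why: Ozonolysis with one equivalent of ozone should take the more electron-rich trisubstituted ring alkene before the 1,1-disubstituted isopropenyl group, and the stereocentre (later C6) is not involved.

Step 2
Reactants: 3 (3R)-6-oxo-3-(prop-1-en-2-yl)heptanal
Product: 4 (5S)-2-methyl-5-(prop-1-en-2-yl)cyclopent-1-ene-1-carbaldehyde
Conditions: piperidine, AcOH (cat.), toluene, reflux (Dean–Stark)
Reagents that add atoms: none
Why: Intramolecular aldol condensation through the piperidine enamine of the aldehyde, which attacks the methyl ketone and dehydrates, should give ring A with C4 (CHO), C10 and C5=C9 in place.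

Step 3
Reactants: 4 (5S)-2-methyl-5-(prop-1-en-2-yl)cyclopent-1-ene-1-carbaldehyde
Product: 5 [(5S)-2-methyl-5-(prop-1-en-2-yl)cyclopent-1-en-1-yl]methanol
Conditions: NaBH4, CeCl3·7H2O, MeOH, 0 °C
Reagents that add atoms: none
Why: Luche reduction delivers hydride 1,2 to the enal and leaves both alkenes untouched.

Step 4
Reactants: 5 [(5S)-2-methyl-5-(prop-1-en-2-yl)cyclopent-1-en-1-yl]methanol
Product: 6 (5S)-1-(bromomethyl)-2-methyl-5-(prop-1-en-2-yl)cyclopent-1-ene
Conditions: CBr4, PPh3, CH2Cl2, 0 °C
Reagents that add atoms: carbon tetrabromide, BrC(Br)(Br)Br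
Why: The Appel reaction converts the primary allylic alcohol into the bromide under neutral conditions, and allylic transposition is disfavoured because the far alkene carbon C9 is fully substituted.

Step 5
Reactants: 7 (S)-3-bromo-2-methylpropan-1-ol
Product: 8 (S)-(3-bromo-2-methylpropoxy)(tert-butyl)dimethylsilane
Conditions: TBSCl, imidazole, CH2Cl2, rt
Reagents that add atoms: tert-butyldimethylsilyl chloride, CC(C)(C)[Si](C)(C)Cl
Why: Standard silylation masks the hydroxyl group (later C15–O) so that the bromide end (C3) can be turned into a Grignard reagent.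

Step 6
Reactants: 8 (S)-(3-bromo-2-methylpropoxy)(tert-butyl)dimethylsilane, 6 (5S)-1-(bromomethyl)-2-methyl-5-(prop-1-en-2-yl)cyclopent-1-ene
Product: 10 tert-butyl(dimethyl){(2R)-2-methyl-4-[(5S)-2-methyl-5-(prop-1-en-2-yl)cyclopent-1-en-1-yl]butoxy}silane, via Grignard reagent 9 (not isolated)
Conditions: Mg, THF, reflux; then 6, Li2CuCl4 (cat.), THF, −78 °C to 0 °C
Reagents that add atoms: none
Why: Copper-catalysed cross-coupling of a primary alkyl Grignard reagent with an allylic bromide forms C3–C4 by direct displacement, because attack at the fully substituted C9 is blocked, and C2 lies β to the metal and is not affected.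

Step 7
Reactants: 10 tert-butyl(dimethyl){(2R)-2-methyl-4-[(5S)-2-methyl-5-(prop-1-en-2-yl)cyclopent-1-en-1-yl]butoxy}silane
Product: 11 (2R)-2-methyl-4-[(5S)-2-methyl-5-(prop-1-en-2-yl)cyclopent-1-en-1-yl]butan-1-ol
Conditions: Bu4NF, THF, rt
Reagents that add atoms: none
Why: Fluoride desilylation frees the primary alcohol and affects nothing else in this hydrocarbon framework.

Step 8
Reactants: 11 (2R)-2-methyl-4-[(5S)-2-methyl-5-(prop-1-en-2-yl)cyclopent-1-en-1-yl]butan-1-ol, 12 methyl (triphenylphosphoranylidene)acetate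
Product: 14 methyl (2E,4R)-4-methyl-6-[(5S)-2-methyl-5-(prop-1-en-2-yl)cyclopent-1-en-1-yl]hex-2-enoate, via aldehyde 13 (not isolated)
Conditions: PhI(OAc)2, TEMPO (cat.), CH2Cl2, rt; then 12, rt
Reagents that add atoms: none
Why: Oxoammonium oxidation followed in the same flask by a Wittig reaction with the stabilised ylide should give the E-enoate and spares the epimerisable α-methyl aldehyde (C2) an isolation.

Step 9
Reactants: 14 methyl (2E,4R)-4-methyl-6-[(5S)-2-methyl-5-(prop-1-en-2-yl)cyclopent-1-en-1-yl]hex-2-enoate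
Product: 15 methyl 2-[(3aS,5S,6R)-1,4,4,6-tetramethyl-2,3,3a,4,5,6,7,8-octahydroazulen-5-yl]acetate
Conditions: Fe(acac)3 (30 mol %), PhSiH3 (slow addition), EtOH/HOCH2CH2OH, 60 °C, 0.01 M
Reagents that add atoms: none
Why: Proposed new method: Fe(acac)3 and PhSiH3 in ethanol form a trivalent iron hydride that passes a hydrogen atom to the terminal CH2 (C14) of the isopropenyl group, which completes the gem-dimethyl unit and places a tertiary radical on C12; this nucleophilic radical adds to the electron-poor β-carbon C15 of the enoate, and the α-ester radical at C16 is reduced by divalent iron to the enolate and protonated by ethanol, which returns trivalent iron. The closest known reaction type is the iron-catalysed reductive olefin coupling (hydrogen-atom-transfer Giese reaction), whose intramolecular form is established for five- and six-membered rings. Ring B closes 7-exo-trig, helped by the cyclopentene, which fixes C6 and the sp2 carbon C5 in one plane and leaves only the C4–C3–C2 segment free to rotate. The new stereocentre C15 should be set by a transition state with the C2 methyl group pseudo-equatorial and the ester arm anti to it (C16 trans to C1), but either epimer serves because C15 becomes sp2 in step 12. Hydrogen-atom transfer must go to the 1,1-disubstituted alkene only, which the steric shielding of tetrasubstituted C5=C9 and the electron poverty of the enoate secure, and closure must outrun a second hydrogen-atom transfer or loss of H6, which high dilution and slow silane addition favour. C6 and C2 take no part and keep their configuration.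

Step 10
Reactants: 15 methyl 2-[(3aS,5S,6R)-1,4,4,6-tetramethyl-2,3,3a,4,5,6,7,8-octahydroazulen-5-yl]acetate
Product: 16 2-[(3aS,5S,6R)-1,4,4,6-tetramethyl-2,3,3a,4,5,6,7,8-octahydroazulen-5-yl]ethan-1-ol
Conditions: LiAlH4, THF, 0 °C
Reagents that add atoms: none
Why: Hydride reduction removes the ester before the borane step, so that C5=C9 is the only group left for borane to add to.

Step 11
Reactants: 16 2-[(3aS,5S,6R)-1,4,4,6-tetramethyl-2,3,3a,4,5,6,7,8-octahydroazulen-5-yl]ethan-1-ol
Product: 18 (1R,3aR,5S,6R,8aR)-5-(2-hydroxyethyl)-1,4,4,6-tetramethyldecahydroazulen-1-ol, via C9 alkylborane 17 (not isolated)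
Conditions: BH3·THF (excess), THF, 0 °C to rt; then NaOH, H2O2, H2O, 0 °C to 40 °C
Reagents that add atoms: hydrogen peroxide, OO
Why: Hydroboration–oxidation, the classic syn hydration of 1,2-dialkylcyclopentenes, should bring borane to the face of C5=C9 turned away from C12 and its methyl groups, with boron on the less crowded C9 and hydrogen on C5, and oxidation with retention then leaves H5 and O11 cis to each other and to H6, which sets C5 and C9 (the free alcohol only consumes borane).

Step 12
Reactants: 18 (1R,3aR,5S,6R,8aR)-5-(2-hydroxyethyl)-1,4,4,6-tetramethyldecahydroazulen-1-ol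
Product: 20 (2E)-2-[(1R,3aR,6R,8aR)-1-hydroxy-1,4,4,6-tetramethyloctahydroazulen-5(1H)-ylidene]acetaldehyde, via saturated hydroxy aldehyde 19 (not isolated)
Conditions: 2-iodoxybenzoic acid (IBX, 3 equiv), DMSO/fluorobenzene, rt then 70 °C
Reagents that add atoms: none
Why: IBX oxidises the primary alcohol and, on warming, dehydrogenates the enolisable aldehyde (IBX α,β-dehydrogenation) at its only β-hydrogen H15; C16 is planar in the enol, so allylic 1,3-strain decides the geometry and turns the formyl group away from quaternary C12 to give the E alkene of the target, while the tertiary alcohol cannot be oxidised.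

Step 13
Reactants: 20 (2E)-2-[(1R,3aR,6R,8aR)-1-hydroxy-1,4,4,6-tetramethyloctahydroazulen-5(1H)-ylidene]acetaldehyde
Product: 21 C9 triethylsilyl ether of enal 20
Conditions: TESOTf, 2,6-lutidine, CH2Cl2, −78 °C to 0 °C
Reagents that add atoms: triethylsilyl trifluoromethanesulfonate, CC[Si](CC)(CC)OS(=O)(=O)C(F)(F)F
Why: Silyl triflate silylation covers the tertiary hydroxyl group, which would otherwise shuttle protons during the enolate alkylation of step 20, and the weak base at low temperature should leave the enal alone.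

Step 14
Reactants: 21 C9 triethylsilyl ether of enal 20
Product: 22 (2E)-2-[(1R,3aR,6R,8aR)-1,4,4,6-tetramethyl-1-(triethylsilyloxy)octahydroazulen-5(1H)-ylidene]ethan-1-ol
Conditions: NaBH4, CeCl3·7H2O, MeOH, −20 °C
Reagents that add atoms: none
Why: Luche reduction gives the allylic alcohol by 1,2-addition, with the alkene geometry and the tertiary silyl ether unchanged.

Step 15
Reactants: 22 (2E)-2-[(1R,3aR,6R,8aR)-1,4,4,6-tetramethyl-1-(triethylsilyloxy)octahydroazulen-5(1H)-ylidene]ethan-1-ol
Product: 23 A/B allylic bromide (C17–Br, C15=C16 E, C9–OSiEt3)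
Conditions: CBr4, PPh3, CH2Cl2, −20 °C
Reagents that add atoms: carbon tetrabromide, BrC(Br)(Br)Br
Why: The Appel reaction gives the primary allylic bromide under neutral conditions, and transposition to fully substituted, neopentyl C15 is not expected.

Step 16
Reactants: 24 (E)-geranylacetone
Product: 25 4-[(2R,3R)-3-{2-[(2R)-3,3-dimethyloxiran-2-yl]ethyl}-3-methyloxiran-2-yl]butan-2-one
Conditions: 1,2:4,5-di-O-isopropylidene-β-D-erythro-2,3-hexodiulo-2,6-pyranose (30 mol %), KHSO5 (as 2KHSO5·KHSO4·K2SO4), K2CO3, Bu4NHSO4, Na2B4O7 buffer, MeCN/CH2(OMe)2/H2O, 0 °C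
Reagents that add atoms: potassium peroxymonosulfate, [K+].[O-]S(=O)(=O)OO
Why: In the Shi asymmetric epoxidation the dioxirane of the D-fructose-derived ketone meets both trisubstituted alkenes through the spiro transition state in the same facial sense, which sets C23, C19 and C29 as R, and the saturated ketone is inert.

Step 17
Reactants: 25 4-[(2R,3R)-3-{2-[(2R)-3,3-dimethyloxiran-2-yl]ethyl}-3-methyloxiran-2-yl]butan-2-one
Product: 27 terminal tert-butyldimethylsilyl enol ether of 25 (C18H2=C32–OSi), via lithium enolate 26 (not isolated)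
Conditions: LiN(iPr)2, THF, −78 °C; then TBSCl, DMPU, −78 °C to 0 °C
Reagents that add atoms: tert-butyldimethylsilyl chloride, CC(C)(C)[Si](C)(C)Cl
Why: Kinetic deprotonation of the methyl ketone at its methyl group (C18) and O-silylation give the less substituted enol silane, and the epoxides tolerate the amide base at low temperature.

Step 18
Reactants: 27 terminal tert-butyldimethylsilyl enol ether of 25 (C18H2=C32–OSi)
Product: 28 (3R,5aR,9aR)-3-(tert-butyldimethylsilyloxy)-2,2,5a-trimethyloctahydrobenzo[b]oxepin-7(2H)-one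
Conditions: TBSOTf, 2,6-di-tert-butyl-4-methylpyridine, CH2Cl2, −78 °C
Reagents that add atoms: none
Why: In this Lewis-acid-triggered epoxide-opening cascade ended by an enol silane (tandem oxa-/carbacyclisation of a 1,5-diepoxide), O28 of the inner epoxide opens the silylated terminal epoxide at tertiary C25, C18 then opens the epoxonium ion at tertiary C19 with inversion through a chair, rings D and C form trans-fused with C23 and C29 carried over from 25, and the silyl cation released from the oxocarbenium ion re-forms TBSOTf.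

Step 19
Reactants: 28 (3R,5aR,9aR)-3-(tert-butyldimethylsilyloxy)-2,2,5a-trimethyloctahydrobenzo[b]oxepin-7(2H)-one
Product: 29 (3R,5aR,9aR)-3-(tert-butyldimethylsilyloxy)-2,2,5a-trimethyl-3,4,5,5a,6,9a-hexahydrobenzo[b]oxepin-7(2H)-one
Conditions: IBX, DMSO/toluene, 70 °C
Reagents that add atoms: none
Why: In this IBX α,β-dehydrogenation of a cyclohexanone only C30–C31 can be desaturated and no dienone can follow because C19 is quaternary, and the enone leaves C18 as the only site for kinetic α′-deprotonation.

Step 20
Reactants: 29 (3R,5aR,9aR)-3-(tert-butyldimethylsilyloxy)-2,2,5a-trimethyl-3,4,5,5a,6,9a-hexahydrobenzo[b]oxepin-7(2H)-one, 23 A/B allylic bromide (C17–Br, C15=C16 E, C9–OSiEt3)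
Product: 31 coupled enone (C17–C18 formed, C17 anti to the C20 methyl group), via lithium dienolate 30 (not isolated)
Conditions: LiN(iPr)2, THF, −78 °C; then 23, DMPU, −78 °C to −20 °C
Reagents that add atoms: none
Why: Kinetic α′-deprotonation of the cyclohexenone to the cross-conjugated dienolate and SN2 alkylation with the primary allylic bromide (as in the α′-alkylation of isophorone next to its quaternary carbon) form C17–C18 without touching the C15=C16 geometry, and the electrophile should enter anti to the axial C20 methyl group, a bias that step 21 corrects.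

Step 21
Reactants: 31 coupled enone (C17–C18 formed, C17 anti to the C20 methyl group)
Product: 33 coupled ketone (C32=O, C18 R with the side chain equatorial), via phenylsilyl enol ether 32 (not isolated)
Conditions: [(Ph3P)CuH]6 (cat.), PhSiH3, toluene, rt; then NaOMe (cat.), MeOH, rt
Reagents that add atoms: none
Why: Copper hydride conjugate reduction touches only the enone, and methoxide then releases the ketone from the silyl enol ether and equilibrates enolisable C18 to the epimer with the side chain equatorial, which is the configuration of the target.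

Step 22
Reactants: 33 coupled ketone (C32=O, C18 R with the side chain equatorial)
Product: 34 O11-triethylsilyl O24-tert-butyldimethylsilyl ether of the target
Conditions: MeMgBr, CeCl3, THF, −78 °C to 0 °C
Reagents that add atoms: methylmagnesium bromide, C[Mg]Br
Why: The cerium-modified Grignard 1,2-addition suppresses enolisation, and because the axial C20 methyl group blocks the axial trajectory the methyl group enters equatorially, which gives axial O34 cis to C20 and C17 (C32 S).

Step 23
Reactants: 34 O11-triethylsilyl O24-tert-butyldimethylsilyl ether of the target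
Product: 35 target CNP0167890.2
Conditions: Bu4NF, THF, 50 °C
Reagents that add atoms: none
Why: Fluoride removes both silyl ethers under non-acidic conditions, so the tertiary alcohols and the trisubstituted alkene run no risk of ionisation or cyclisation.

Compound list
1 | (R)-(+)-limonene | CC1=CC[C@@H](CC1)C(C)=C | starting material
2 | limonene ring ozonide (1,2,4-trioxolane across the former ring alkene) | CC12CC[C@H](CC(OO1)O2)C(C)=C | intermediate
3 | (3R)-6-oxo-3-(prop-1-en-2-yl)heptanal | CC(=O)CC[C@H](CC=O)C(C)=C | intermediate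
4 | (5S)-2-methyl-5-(prop-1-en-2-yl)cyclopent-1-ene-1-carbaldehyde | O=CC1=C(C)CC[C@H]1C(C)=C | intermediate
5 | [(5S)-2-methyl-5-(prop-1-en-2-yl)cyclopent-1-en-1-yl]methanol | OCC1=C(C)CC[C@H]1C(C)=C | intermediate
6 | (5S)-1-(bromomethyl)-2-methyl-5-(prop-1-en-2-yl)cyclopent-1-ene | BrCC1=C(C)CC[C@H]1C(C)=C | intermediate
7 | (S)-3-bromo-2-methylpropan-1-ol | C[C@@H](CO)CBr | starting material
8 | (S)-(3-bromo-2-methylpropoxy)(tert-butyl)dimethylsilane | C[C@@H](CO[Si](C)(C)C(C)(C)C)CBr | intermediate
9 | [(S)-3-(tert-butyldimethylsilyloxy)-2-methylpropyl]magnesium bromide | C[C@@H](CO[Si](C)(C)C(C)(C)C)C[Mg]Br | intermediate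
10 | tert-butyl(dimethyl){(2R)-2-methyl-4-[(5S)-2-methyl-5-(prop-1-en-2-yl)cyclopent-1-en-1-yl]butoxy}silane | C[C@@H](CO[Si](C)(C)C(C)(C)C)CCC1=C(C)CC[C@H]1C(C)=C | intermediate
11 | (2R)-2-methyl-4-[(5S)-2-methyl-5-(prop-1-en-2-yl)cyclopent-1-en-1-yl]butan-1-ol | C[C@@H](CO)CCC1=C(C)CC[C@H]1C(C)=C | intermediate
12 | methyl (triphenylphosphoranylidene)acetate | COC(=O)C=P(c1ccccc1)(c1ccccc1)c1ccccc1 | starting material
13 | (2R)-2-methyl-4-[(5S)-2-methyl-5-(prop-1-en-2-yl)cyclopent-1-en-1-yl]butanal | C[C@@H](C=O)CCC1=C(C)CC[C@H]1C(C)=C | intermediate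
14 | methyl (2E,4R)-4-methyl-6-[(5S)-2-methyl-5-(prop-1-en-2-yl)cyclopent-1-en-1-yl]hex-2-enoate | C[C@H](CCC1=C(C)CC[C@H]1C(C)=C)/C=C/C(=O)OC | intermediate
15 | methyl 2-[(3aS,5S,6R)-1,4,4,6-tetramethyl-2,3,3a,4,5,6,7,8-octahydroazulen-5-yl]acetate | C[C@@H]1CCC2=C(C)CC[C@H]2C(C)(C)[C@H]1CC(=O)OC | intermediate
16 | 2-[(3aS,5S,6R)-1,4,4,6-tetramethyl-2,3,3a,4,5,6,7,8-octahydroazulen-5-yl]ethan-1-ol | C[C@@H]1CCC2=C(C)CC[C@H]2C(C)(C)[C@H]1CCO | intermediate
17 | C9 alkylborane (BH2 on C9, H on C5, C17–O–BH2) | C[C@@H]1CC[C@@H]2[C@@H](CC[C@@]2(C)B)C(C)(C)[C@H]1CCOB | intermediate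
18 | (1R,3aR,5S,6R,8aR)-5-(2-hydroxyethyl)-1,4,4,6-tetramethyldecahydroazulen-1-ol | C[C@@H]1CC[C@@H]2[C@@H](CC[C@@]2(C)O)C(C)(C)[C@H]1CCO | intermediate
19 | 2-[(1R,3aR,5S,6R,8aR)-1-hydroxy-1,4,4,6-tetramethyldecahydroazulen-5-yl]acetaldehyde | C[C@@H]1CC[C@@H]2[C@@H](CC[C@@]2(C)O)C(C)(C)[C@H]1CC=O | intermediate
20 | (2E)-2-[(1R,3aR,6R,8aR)-1-hydroxy-1,4,4,6-tetramethyloctahydroazulen-5(1H)-ylidene]acetaldehyde | C[C@@H]1CC[C@@H]2[C@@H](CC[C@@]2(C)O)C(C)(C)/C1=C/C=O | intermediate
21 | C9 triethylsilyl ether of enal 20 | C[C@@H]1CC[C@@H]2[C@@H](CC[C@@]2(C)O[Si](CC)(CC)CC)C(C)(C)/C1=C/C=O | intermediate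
22 | (2E)-2-[(1R,3aR,6R,8aR)-1,4,4,6-tetramethyl-1-(triethylsilyloxy)octahydroazulen-5(1H)-ylidene]ethan-1-ol | C[C@@H]1CC[C@@H]2[C@@H](CC[C@@]2(C)O[Si](CC)(CC)CC)C(C)(C)/C1=C/CO | intermediate
23 | A/B allylic bromide (C17–Br, C15=C16 E, C9–OSiEt3) | C[C@@H]1CC[C@@H]2[C@@H](CC[C@@]2(C)O[Si](CC)(CC)CC)C(C)(C)/C1=C/CBr | intermediate
24 | (E)-geranylacetone | CC(C)=CCC/C(C)=C/CCC(C)=O | starting material
25 | 4-[(2R,3R)-3-{2-[(2R)-3,3-dimethyloxiran-2-yl]ethyl}-3-methyloxiran-2-yl]butan-2-one | CC(=O)CC[C@H]1O[C@]1(C)CC[C@H]1OC1(C)C | intermediate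
26 | terminal lithium enolate of 25 | [Li]OC(=C)CC[C@H]1O[C@]1(C)CC[C@H]1OC1(C)C | intermediate
27 | terminal tert-butyldimethylsilyl enol ether of 25 | C=C(O[Si](C)(C)C(C)(C)C)CC[C@H]1O[C@]1(C)CC[C@H]1OC1(C)C | intermediate
28 | (3R,5aR,9aR)-3-(tert-butyldimethylsilyloxy)-2,2,5a-trimethyloctahydrobenzo[b]oxepin-7(2H)-one | C1[C@@]2(C)CC[C@@H](O[Si](C)(C)C(C)(C)C)C(C)(C)O[C@@H]2CCC1=O | intermediate
29 | (3R,5aR,9aR)-3-(tert-butyldimethylsilyloxy)-2,2,5a-trimethyl-3,4,5,5a,6,9a-hexahydrobenzo[b]oxepin-7(2H)-one | C1[C@@]2(C)CC[C@@H](O[Si](C)(C)C(C)(C)C)C(C)(C)O[C@@H]2C=CC1=O | intermediate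
30 | cross-conjugated lithium dienolate of 29 (C18=C32–OLi) | C1[C@@]2(C)CC[C@@H](O[Si](C)(C)C(C)(C)C)C(C)(C)O[C@@H]2C=CC(O[Li])=1 | intermediate
31 | coupled enone, C17 anti to the C20 methyl group | C[C@@H]1CC[C@@H]2[C@@H](CC[C@@]2(C)O[Si](CC)(CC)CC)C(C)(C)/C1=C/C[C@H]1[C@@]2(C)CC[C@@H](O[Si](C)(C)C(C)(C)C)C(C)(C)O[C@@H]2C=CC1=O | intermediate
32 | phenylsilyl enol ether (C31=C32–OSiH2Ph) of the reduced enone | C[C@@H]1CC[C@@H]2[C@@H](CC[C@@]2(C)O[Si](CC)(CC)CC)C(C)(C)/C1=C/C[C@H]1[C@@]2(C)CC[C@@H](O[Si](C)(C)C(C)(C)C)C(C)(C)O[C@@H]2CC=C1O[SiH2]c1ccccc1 | intermediate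
33 | coupled ketone, C18 R (side chain equatorial) | C[C@@H]1CC[C@@H]2[C@@H](CC[C@@]2(C)O[Si](CC)(CC)CC)C(C)(C)/C1=C/C[C@@H]1[C@@]2(C)CC[C@@H](O[Si](C)(C)C(C)(C)C)C(C)(C)O[C@@H]2CCC1=O | intermediate
34 | O11-triethylsilyl O24-tert-butyldimethylsilyl ether of the target | C[C@@H]1CC[C@@H]2[C@@H](CC[C@@]2(C)O[Si](CC)(CC)CC)C(C)(C)/C1=C/C[C@@H]1[C@@]2(C)CC[C@@H](O[Si](C)(C)C(C)(C)C)C(C)(C)O[C@@H]2CC[C@]1(C)O | intermediate
35 | CNP0167890.2 | C[C@@H]1CC[C@@H]2[C@@H](CC[C@@]2(C)O)C(C)(C)/C1=C/C[C@@H]1[C@@]2(C)CC[C@@H](O)C(C)(C)O[C@@H]2CC[C@]1(C)O | target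

Total step count: 23. Longest linear sequence: 18 steps (1–4, 6–15, 20–23).

Steps most likely to fail

1. Step 9. The seven-membered closure may be slower than a second hydrogen-atom transfer to the C12 radical. It may also be slower than loss of H6, which would move the alkene into conjugation and erase C6.
The fallback replaces the radical by an organopalladium closure of the same bond and uses known reaction types only. It sets out from aldehyde 13, isolated by leaving the ylide out of step 8.
- Corey–Fuchs olefination (CBr4, PPh3) gives the 1,1-dibromoalkene F1.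
- n-BuLi followed by ClCO2Me gives the ynoate F2.
- NaI in AcOH adds HI to give the (Z)-β-iodoenoate F3.
- A reductive Heck cyclisation (Pd(OAc)2, PPh3, HCO2Na, DMF, 80 °C) lets the vinylpalladium species add 7-exo-trig across C12=C14 and form C12–C15. The neopentyl alkylpalladium intermediate has no β-hydrogen and is reduced by formate to the second methyl group, which gives the bicyclic dienoate F4.
- Conjugate reduction with Mg in MeOH saturates C15=C16, and the route is rejoined at 15.

2. Step 11. Borane may add sluggishly to the hindered tetrasubstituted alkene. Boron may also end on C5 instead of C9, or facial selectivity may be poor.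
The fallback sets out from 16 and delivers oxygen first and hydrogen second. m-Chloroperbenzoic acid epoxidises C5=C9 on the face away from C12 to give the epoxy alcohol F5, which fixes O11. Reductive epoxide opening with trivalent titanium (Cp2TiCl2, Mn, H2O, THF) should then break the C5–O bond at the more congested carbon. The ring-fusion radical should take up hydrogen on the face not screened by the C12 methyl groups. The route is rejoined at 18.

3. Step 12. The dehydrogenation may stall at the aldehyde stage because H15 is flanked by a quaternary carbon. It may also run on to further desaturation, with loss of the C2 configuration.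
The fallback sets out from 18. TEMPO/PhI(OAc)2 stops at hydroxy aldehyde 19, which is isolated this time. TESOTf and Et3N silylate both O11 and the aldehyde enol to give the bis(triethylsilyl) enol ether F6. A Saegusa–Ito oxidation (Pd(OAc)2, MeCN) then gives the E-enal through an equilibrating palladium enolate. The route is rejoined at 21, so step 13 is no longer needed.

Further compounds
F1 | step 9 | (3R)-1,1-dibromo-3-methyl-5-[(5S)-2-methyl-5-(prop-1-en-2-yl)cyclopent-1-en-1-yl]pent-1-ene | C[C@@H](C=C(Br)Br)CCC1=C(C)CC[C@H]1C(C)=C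
F2 | step 9 | methyl (4R)-4-methyl-6-[(5S)-2-methyl-5-(prop-1-en-2-yl)cyclopent-1-en-1-yl]hex-2-ynoate | C[C@@H](C#CC(=O)OC)CCC1=C(C)CC[C@H]1C(C)=C
F3 | step 9 | methyl (2Z,4R)-3-iodo-4-methyl-6-[(5S)-2-methyl-5-(prop-1-en-2-yl)cyclopent-1-en-1-yl]hex-2-enoate | C[C@@H](/C(I)=C/C(=O)OC)CCC1=C(C)CC[C@H]1C(C)=C
F4 | step 9 | methyl (2Z)-2-[(3aS,6R)-1,4,4,6-tetramethyl-2,3,3a,4,7,8-hexahydroazulen-5(6H)-ylidene]acetate | C[C@@H]1CCC2=C(C)CC[C@H]2C(C)(C)/C1=C\C(=O)OC
F5 | step 11 | C5–C9 epoxide of 16 (oxygen on the face opposite C12) | C[C@@H]1CC[C@@]23O[C@]2(C)CC[C@H]3C(C)(C)[C@H]1CCO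
F6 | step 12 | bis(triethylsilyl) compound: O11 silyl ether and (Z)-silyl enol ether of 19 | C[C@@H]1CC[C@@H]2[C@@H](CC[C@@]2(C)O[Si](CC)(CC)CC)C(C)(C)[C@H]1/C=C\O[Si](CC)(CC)CC
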